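**Strategy**

The route rests on disconnecting the C2=C3 double bond of cyclopentene ring A (indene numbering). Ring A's only unsaturation links two carbons that hang from the trans-disposed C7a and C3a positions of cyclohexene ring B. A ring-closing metathesis of a diene carrying an (R)-but-3-en-2-yl arm at C7a and a but-1-en-2-yl arm at C3a therefore closes the trans-fused bicycle in one operation, losing only ethene. The precursor is a fully substituted cyclohexene made from the butadiene–dimethylmaleic anhydride adduct: alkaloid-mediated desymmetrisation fixes both quaternary centres (C4, C5), bromolactonisation relays them to an enone, and conjugate addition, allylation and methylation add the remaining carbons.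

Key step: step 15

Remarks and assumptions
- Locants in the text are those of the target: ring A = C1, C2, C3, C3a, C7a; ring B = C3a, C4, C5, C6, C7, C7a.
- In step 2, the alkaloid meant is the one that opens anhydride 3 in the sense that gives (1S,2R)-4.
- Assumption: the (S,S,S) phosphoramidite in step 12 is taken to give the (R)-but-3-en-2-yl unit. If the sense is opposite, its enantiomer is used.
- Reagents 14 and 19 are each made in one step because their commercial supply is uncertain.

**Route**

Step 1
Reactants: 1 2,3-dimethylmaleic anhydride; 2 buta-1,3-diene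
Product: 3 cis-1,2-dimethylcyclohex-4-ene-1,2-dicarboxylic anhydride (meso)
Conditions: excess 2, hydroquinone (cat.), sealed tube, 190 °C
Reagents that add atoms: none
Why: Thermal Diels–Alder reaction: suprafacial addition of the diene to the tetrasubstituted alkene of 1 places the two methyl groups cis, so both future quaternary carbons (C4 and C5) are created together in a meso anhydride.

Step 2
Reactants: 3 meso anhydride
Product: 4 (1S,2R)-2-(methoxycarbonyl)-1,2-dimethylcyclohex-4-ene-1-carboxylic acid
Conditions: MeOH (3 equiv), quinine or quinidine (1.1 equiv, pseudoenantiomer chosen for (1S,2R)-4), toluene, −40 °C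
Reagents that add atoms: methanol, CO
Why: Cinchona-alkaloid-mediated desymmetrising methanolysis of a meso anhydride: the chiral amine acts as a general base that differentiates the two enantiotopic carbonyl groups, which fixes the absolute configuration of C4 and C5 and leaves the free acid on the future C5 and the ester on the future C4.

Step 3
Reactants: 4 hemiester
Product: 5 methyl (1S,2R,4R,5R)-4-bromo-1,2-dimethyl-7-oxo-6-oxabicyclo[3.2.1]octane-2-carboxylate
Conditions: N-bromosuccinimide, NaHCO3 (cat.), CH2Cl2, 0 °C to rt, dark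
Reagents that add atoms: N-bromosuccinimide, O=C1CCC(=O)N1Br
Why: Bromolactonisation: the carboxylate opens the bromonium ion anti at the alkene carbon that closes the five-membered lactone, which puts oxygen on the future C7 on the face of the C5 carboxyl and bromine trans to it on the future C7a.

Step 4
Reactants: 5 bromolactone
Product: 6 methyl (1S,2R,5R)-1,2-dimethyl-7-oxo-6-oxabicyclo[3.2.1]oct-3-ene-2-carboxylate
Conditions: DBU, toluene, 110 °C
Reagents that add atoms: none
Why: E2 dehydrobromination: the axial bromide has an anti-periplanar hydrogen only on the future C3a, so the allylic bridged lactone with a C7a=C3a alkene should form.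

Step 5
Reactants: 6 allylic lactone
Product: 7 methyl (1S,2R,5R)-7-hydroxy-1,2-dimethyl-6-oxabicyclo[3.2.1]oct-3-ene-2-carboxylate (lactol, both epimers at the hemiacetal carbon)
Conditions: i-Bu2AlH (1.05 equiv), CH2Cl2, −78 °C; aq. potassium sodium tartrate
Reagents that add atoms: none
Why: Partial reduction of a lactone to a lactol: the strained bridged γ-lactone gives a stable tetrahedral aluminate at −78 °C and should react faster than the methyl ester on the doubly flanked quaternary carbon.

Step 6
Reactants: 7 lactol; 8 diethyl [(2E)-3-phenylprop-2-en-1-yl]phosphonate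
Product: 10 methyl (1R,4R,6R)-4-hydroxy-1,6-dimethyl-6-[(1E,3E)-4-phenylbuta-1,3-dien-1-yl]cyclohex-2-ene-1-carboxylate, via lithiated phosphonate 9 (not isolated)
Conditions: 8, LiN(SiMe3)2 (2.3 equiv), THF, −78 °C; then 7, −78 °C to rt; aq. NH4Cl
Reagents that add atoms: none
Why: Horner–Wadsworth–Emmons olefination of the hydroxy aldehyde tautomer of the lactol with an allylic phosphonate anion: syn elimination from the thermodynamically preferred adduct should give the new alkene with E geometry, completing the (1E,3E)-4-phenylbuta-1,3-dienyl chain on C5 and releasing the allylic C7 alcohol.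

Step 7
Reactants: 10 allylic alcohol
Product: 11 methyl (1R,6R)-1,6-dimethyl-4-oxo-6-[(1E,3E)-4-phenylbuta-1,3-dien-1-yl]cyclohex-2-ene-1-carboxylate
Conditions: Dess–Martin periodinane, NaHCO3, CH2Cl2, 0 °C to rt
Reagents that add atoms: none
Why: Dess–Martin oxidation of the allylic alcohol gives the cyclohexenone without touching a stereocentre.

Step 8
Reactants: 12 2-bromobut-1-ene
Product: 14 2-(but-1-en-2-yl)-4,4,5,5-tetramethyl-1,3,2-dioxaborolane, via but-1-en-2-ylmagnesium bromide 13 (not isolated)
Conditions: Mg, THF, rt; then 2-isopropoxy-4,4,5,5-tetramethyl-1,3,2-dioxaborolane, −78 °C to rt; aq. NH4Cl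
Reagents that add atoms: 2-isopropoxy-4,4,5,5-tetramethyl-1,3,2-dioxaborolane, CC(C)OB1OC(C)(C)C(C)(C)O1
Why: Grignard formation from the alkenyl bromide and electrophilic borylation with an isopropoxy pinacol boronate give the alkenyl boronic ester.

Step 9
Reactants: 11 enone; 14 alkenyl boronate
Product: 15 methyl (1R,2R,6R)-6-(but-1-en-2-yl)-1,2-dimethyl-4-oxo-2-[(1E,3E)-4-phenylbuta-1,3-dien-1-yl]cyclohexane-1-carboxylate
Conditions: [RhCl(C2H4)2]2 (3 mol%), (R)-BINAP (6.6 mol%), 14 (3 equiv), KOH (0.5 equiv), 1,4-dioxane/H2O (10:1), 80 °C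
Reagents that add atoms: none
Why: Rhodium-catalysed asymmetric 1,4-addition of an alkenylboron reagent (Hayashi–Miyaura reaction): the alkenyl–rhodium species adds to the enone under catalyst control, and (R)-BINAP, which gives (R)-3-substituted cyclohexanones from cyclohex-2-enone, directs the group to the face of C3a anti to the C4 ester, setting C3a before the rhodium enolate is protonated.

Step 10
Reactants: 15 ketone
Product: 17 methyl (1R,2R,6R)-2-(but-1-en-2-yl)-1,6-dimethyl-6-[(1E,3E)-4-phenylbuta-1,3-dien-1-yl]-4-[(trimethylsilyl)oxy]cyclohex-3-ene-1-carboxylate, via lithium enolate 16 (not isolated)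
Conditions: LiN(SiMe3)2, THF, −78 °C; then Me3SiCl, Et3N
Reagents that add atoms: chlorotrimethylsilane, C[Si](C)(C)Cl
Why: Kinetic enolisation and O-silylation: the amide base should remove a proton from the α-methylene next to the tertiary C3a in preference to the neopentyl-type α-methylene next to quaternary C5, giving the regio-defined silyl enol ether.

Step 11
Reactants: 18 (2E)-but-2-en-1-ol
Product: 19 (2E)-but-2-en-1-yl methyl carbonate
Conditions: ClCO2Me, pyridine, CH2Cl2, 0 °C
Reagents that add atoms: methyl chloroformate, COC(=O)Cl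
Why: O-Acylation of the allylic alcohol with a chloroformate gives the allylic carbonate needed as electrophile.

Step 12
Reactants: 17 silyl enol ether; 19 allylic carbonate
Product: 20 methyl (1R,2R,5S,6R)-5-[(2R)-but-3-en-2-yl]-6-(but-1-en-2-yl)-1,2-dimethyl-4-oxo-2-[(1E,3E)-4-phenylbuta-1,3-dien-1-yl]cyclohexane-1-carboxylate
Conditions: [Ir(cod)Cl]2 (2 mol%), (11bS)-N,N-bis[(1S)-1-phenylethyl]dinaphtho[2,1-d:1',2'-f][1,3,2]dioxaphosphepin-4-amine (4 mol%), CsF (0.4 equiv), ZnF2 (1.5 equiv), DME, 50 °C
Reagents that add atoms: none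
Why: Iridium-catalysed branched-selective allylic alkylation of a fluoride-activated silyl enol ether: the enolate carbon (C7a) attacks the substituted terminus of the allyliridium intermediate anti to the adjacent C3a arm, which sets C7a trans to C3a, and the chiral phosphoramidite sets the (R) configuration of the new methyl-bearing centre (C1).

Step 13
Reactants: 20 ketone
Product: 22 methyl (1R,2S,5S,6R)-5-[(2R)-but-3-en-2-yl]-6-(but-1-en-2-yl)-1,2-dimethyl-2-[(1E,3E)-4-phenylbuta-1,3-dien-1-yl]-4-{[(trifluoromethyl)sulfonyl]oxy}cyclohex-3-ene-1-carboxylate, via potassium enolate 21 (not isolated)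
Conditions: KN(SiMe3)2, THF, −78 °C; then PhNTf2, −78 to 0 °C; aq. NH4Cl
Reagents that add atoms: N-phenylbis(trifluoromethanesulfonimide), O=S(=O)(N(c1ccccc1)S(=O)(=O)C(F)(F)F)C(F)(F)F
Why: Kinetic enolisation toward the only α-methylene (C6; the other α-position is a hindered methine) and O-triflation with PhNTf2 give the alkenyl triflate.

Step 14
Reactants: 22 alkenyl triflate
Product: 23 methyl (1R,2S,5S,6R)-5-[(2R)-but-3-en-2-yl]-6-(but-1-en-2-yl)-1,2,4-trimethyl-2-[(1E,3E)-4-phenylbuta-1,3-dien-1-yl]cyclohex-3-ene-1-carboxylate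
Conditions: MeMgBr, Fe(acac)3 (5 mol%), THF/NMP, −30 to 0 °C
Reagents that add atoms: methylmagnesium bromide, C[Mg]Br
Why: Iron-catalysed cross-coupling of the alkenyl triflate with methylmagnesium bromide (Kumada-type) installs the C7 methyl group at low temperature, conditions under which the hindered ester should survive.

Step 15
Reactants: 23 tetraene ester
Product: 24 methyl (1R,3aR,4R,5S,7aS)-3-ethyl-1,4,5,7-tetramethyl-5-[(1E,3E)-4-phenylbuta-1,3-dien-1-yl]-3a,4,5,7a-tetrahydro-1H-indene-4-carboxylate
Conditions: second-generation Hoveyda–Grubbs catalyst, RuCl2(H2IMes)(=CH–C6H4-2-OiPr) (5 mol%), CH2Cl2 (0.005 M), 40 °C, argon sparge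
Reagents that add atoms: none
Why: Ring-closing olefin metathesis by the Chauvin mechanism: the ruthenium alkylidene loads onto the monosubstituted vinyl group of the C7a arm, undergoes [2+2] cycloaddition with the 1,1-disubstituted alkene of the C3a arm, and cycloreversion of the ruthenacyclobutane releases ethene and the trisubstituted C2=C3 alkene. The closest known reaction type is ring-closing metathesis of 1,6-dienes to trisubstituted cyclopentenes, including trans-fused bicyclo[4.3.0] systems. Ring A (C1, C2, C3, C3a, C7a) is closed as a five-membered carbocycle from a hepta-1,6-diene unit, with loss of ethene as the driving force. No stereocentre is created: C1, C3a and C7a come from steps 9 and 12, and the trans ring fusion follows from the trans-diequatorial arms on ring B. The step needs chemoselectivity for the two terminal alkenes over the trisubstituted ring B alkene and the internal conjugated (E,E)-diene. This should be secured because the vinyl group is the only unhindered terminal alkene for initiation, and five-membered ring closure onto the neighbouring geminal alkene should outpace reaction at the more distant, less reactive internal alkenes.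

Step 16
Reactants: 24 methyl ester
Product: 25 22-nor-zyggomphic acid B, (1R,3aR,4R,5S,7aS)-3-ethyl-1,4,5,7-tetramethyl-5-[(1E,3E)-4-phenylbuta-1,3-dien-1-yl]-3a,4,5,7a-tetrahydro-1H-indene-4-carboxylic acid
Conditions: NaSEt, DMF, 90 °C; then 1 M HCl
Reagents that add atoms: none
Why: SN2 demethylation of the hindered methyl ester by thiolate (alkyl–oxygen cleavage) avoids attack at the shielded carbonyl carbon and leaves all stereocentres and alkenes untouched.

**Compound list**

1 | 2,3-dimethylmaleic anhydride | CC1=C(C)C(=O)OC1=O | starting material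
2 | buta-1,3-diene | C=CC=C | starting material
3 | cis-1,2-dimethylcyclohex-4-ene-1,2-dicarboxylic anhydride (meso) | C1=CC[C@]2(C)C(=O)OC(=O)[C@]2(C)C1 | intermediate
4 | (1S,2R)-2-(methoxycarbonyl)-1,2-dimethylcyclohex-4-ene-1-carboxylic acid | C1=CC[C@](C)(C(=O)O)[C@](C)(C(=O)OC)C1 | intermediate
5 | methyl (1S,2R,4R,5R)-4-bromo-1,2-dimethyl-7-oxo-6-oxabicyclo[3.2.1]octane-2-carboxylate | O=C1O[C@@H]2C[C@@]1(C)[C@](C)(C(=O)OC)C[C@H]2Br | intermediate
6 | methyl (1S,2R,5R)-1,2-dimethyl-7-oxo-6-oxabicyclo[3.2.1]oct-3-ene-2-carboxylate | O=C1O[C@@H]2C[C@@]1(C)[C@](C)(C(=O)OC)C=C2 | intermediate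
7 | methyl (1S,2R,5R)-7-hydroxy-1,2-dimethyl-6-oxabicyclo[3.2.1]oct-3-ene-2-carboxylate (both hemiacetal epimers) | OC1O[C@@H]2C[C@@]1(C)[C@](C)(C(=O)OC)C=C2 | intermediate
8 | diethyl [(2E)-3-phenylprop-2-en-1-yl]phosphonate | CCOP(=O)(C/C=C/c1ccccc1)OCC | starting material
9 | lithium salt of α-deprotonated 8 (not isolated) | [Li+].CCOP(=O)([CH-]/C=C/c1ccccc1)OCC | intermediate
10 | methyl (1R,4R,6R)-4-hydroxy-1,6-dimethyl-6-[(1E,3E)-4-phenylbuta-1,3-dien-1-yl]cyclohex-2-ene-1-carboxylate | O[C@@H]1C[C@](C)(/C=C/C=C/c2ccccc2)[C@](C)(C(=O)OC)C=C1 | intermediate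
11 | methyl (1R,6R)-1,6-dimethyl-4-oxo-6-[(1E,3E)-4-phenylbuta-1,3-dien-1-yl]cyclohex-2-ene-1-carboxylate | O=C1C[C@](C)(/C=C/C=C/c2ccccc2)[C@](C)(C(=O)OC)C=C1 | intermediate
12 | 2-bromobut-1-ene | CCC(Br)=C | starting material
13 | but-1-en-2-ylmagnesium bromide (not isolated) | CCC(=C)[Mg]Br | intermediate
14 | 2-(but-1-en-2-yl)-4,4,5,5-tetramethyl-1,3,2-dioxaborolane | CCC(=C)B1OC(C)(C)C(C)(C)O1 | intermediate
15 | methyl (1R,2R,6R)-6-(but-1-en-2-yl)-1,2-dimethyl-4-oxo-2-[(1E,3E)-4-phenylbuta-1,3-dien-1-yl]cyclohexane-1-carboxylate | O=C1C[C@](C)(/C=C/C=C/c2ccccc2)[C@](C)(C(=O)OC)[C@@H](C(CC)=C)C1 | intermediate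
16 | lithium enolate of 15, enolised toward the carbon next to C3a (not isolated) | [Li+].[O-]C1=C[C@H](C(CC)=C)[C@@](C)(C(=O)OC)[C@@](C)(/C=C/C=C/c2ccccc2)C1 | intermediate
17 | methyl (1R,2R,6R)-2-(but-1-en-2-yl)-1,6-dimethyl-6-[(1E,3E)-4-phenylbuta-1,3-dien-1-yl]-4-[(trimethylsilyl)oxy]cyclohex-3-ene-1-carboxylate | C[Si](C)(C)OC1=C[C@H](C(CC)=C)[C@@](C)(C(=O)OC)[C@@](C)(/C=C/C=C/c2ccccc2)C1 | intermediate
18 | (2E)-but-2-en-1-ol | C/C=C/CO | starting material
19 | (2E)-but-2-en-1-yl methyl carbonate | C/C=C/COC(=O)OC | intermediate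
20 | methyl (1R,2R,5S,6R)-5-[(2R)-but-3-en-2-yl]-6-(but-1-en-2-yl)-1,2-dimethyl-4-oxo-2-[(1E,3E)-4-phenylbuta-1,3-dien-1-yl]cyclohexane-1-carboxylate | C=C[C@@H](C)[C@@H]1C(=O)C[C@](C)(/C=C/C=C/c2ccccc2)[C@](C)(C(=O)OC)[C@H]1C(CC)=C | intermediate
21 | potassium enolate of 20, enolised toward C6 (not isolated) | [K+].C=C[C@@H](C)[C@@H]1C([O-])=C[C@](C)(/C=C/C=C/c2ccccc2)[C@](C)(C(=O)OC)[C@H]1C(CC)=C | intermediate
22 | methyl (1R,2S,5S,6R)-5-[(2R)-but-3-en-2-yl]-6-(but-1-en-2-yl)-1,2-dimethyl-2-[(1E,3E)-4-phenylbuta-1,3-dien-1-yl]-4-{[(trifluoromethyl)sulfonyl]oxy}cyclohex-3-ene-1-carboxylate | C=C[C@@H](C)[C@@H]1C(OS(=O)(=O)C(F)(F)F)=C[C@](C)(/C=C/C=C/c2ccccc2)[C@](C)(C(=O)OC)[C@H]1C(CC)=C | intermediate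
23 | methyl (1R,2S,5S,6R)-5-[(2R)-but-3-en-2-yl]-6-(but-1-en-2-yl)-1,2,4-trimethyl-2-[(1E,3E)-4-phenylbuta-1,3-dien-1-yl]cyclohex-3-ene-1-carboxylate | C=C[C@@H](C)[C@@H]1C(C)=C[C@](C)(/C=C/C=C/c2ccccc2)[C@](C)(C(=O)OC)[C@H]1C(CC)=C | intermediate
24 | methyl (1R,3aR,4R,5S,7aS)-3-ethyl-1,4,5,7-tetramethyl-5-[(1E,3E)-4-phenylbuta-1,3-dien-1-yl]-3a,4,5,7a-tetrahydro-1H-indene-4-carboxylate | CCC1=C[C@@H](C)[C@@H]2C(C)=C[C@](C)(/C=C/C=C/c3ccccc3)[C@](C)(C(=O)OC)[C@@H]12 | intermediate
25 | 22-nor-zyggomphic acid B, (1R,3aR,4R,5S,7aS)-3-ethyl-1,4,5,7-tetramethyl-5-[(1E,3E)-4-phenylbuta-1,3-dien-1-yl]-3a,4,5,7a-tetrahydro-1H-indene-4-carboxylic acid | CCC1=C[C@@H](C)[C@@H]2C(C)=C[C@](C)(/C=C/C=C/c3ccccc3)[C@](C)(C(=O)O)[C@@H]12 | target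

**Step count**

Total: 16 steps. Longest linear sequence: 14 steps (steps 1–7, 9, 10, 12–16).

**Steps most likely to fail**

1. Step 9. The rhodium-catalysed addition may stall because carbometalation must occur at a β-carbon flanked by the quaternary C4, or the catalyst's facial preference may be mismatched with the substrate, eroding face selectivity at C3a. The fallback sets C3a by a stereospecific anti-SN2′ displacement and sets out from 6. Grignard reagent 13 with CuBr·SMe2 (THF, −20 °C) should open the allylic lactone anti to the carboxylate leaving group and give the cyclohexenecarboxylic acid F1. Bromolactonisation (N-bromosuccinimide) should re-form the bridged lactone as the bromolactone F2. Radical debromination (Bu3SnH, AIBN) should give the saturated lactone F3. Reduction with i-Bu2AlH should give the lactol F4, and olefination with anion 9 the hydroxy diene F5. Dess–Martin oxidation of F5 comes back to the route at 15.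

2. Step 12. The allylation may give poor branched-to-linear selectivity, or weak control of the exocyclic centre C1, because a hindered enolate carbon must attack the substituted allyl terminus.

3. Step 15. The ruthenium alkylidene may engage the conjugated phenyl diene, which would truncate the side chain or close a bridged ring between C2 and the diene instead of ring A. The fallback masks the diene and sets out from 23. Liquid SO2 (sealed tube, rt) should add cheletropically to the (E,E)-diene and give the sulfolene F6. Ring-closing metathesis under the conditions of step 15 should then give the bicyclic sulfolene F7. Thermolysis (toluene, 110 °C, NaHCO3) should extrude SO2 stereospecifically to the (E,E)-diene and comes back to the route at 24.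

**Further compounds**

F1 | step 9 | (1S,5R,6R)-5-(but-1-en-2-yl)-6-(methoxycarbonyl)-1,6-dimethylcyclohex-3-ene-1-carboxylic acid | C1=CC[C@](C)(C(=O)O)[C@](C)(C(=O)OC)[C@H]1C(CC)=C
F2 | step 9 | methyl (1S,2R,3R,4R,5R)-4-bromo-3-(but-1-en-2-yl)-1,2-dimethyl-7-oxo-6-oxabicyclo[3.2.1]octane-2-carboxylate | O=C1O[C@@H]2C[C@@]1(C)[C@](C)(C(=O)OC)[C@@H](C(CC)=C)[C@H]2Br
F3 | step 9 | methyl (1S,2R,3R,5S)-3-(but-1-en-2-yl)-1,2-dimethyl-7-oxo-6-oxabicyclo[3.2.1]octane-2-carboxylate | O=C1O[C@@H]2C[C@@]1(C)[C@](C)(C(=O)OC)[C@@H](C(CC)=C)C2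
F4 | step 9 | methyl (1S,2R,3R,5S)-3-(but-1-en-2-yl)-7-hydroxy-1,2-dimethyl-6-oxabicyclo[3.2.1]octane-2-carboxylate (both hemiacetal epimers) | OC1O[C@@H]2C[C@@]1(C)[C@](C)(C(=O)OC)[C@@H](C(CC)=C)C2
F5 | step 9 | methyl (1R,2R,4S,6R)-6-(but-1-en-2-yl)-4-hydroxy-1,2-dimethyl-2-[(1E,3E)-4-phenylbuta-1,3-dien-1-yl]cyclohexane-1-carboxylate | O[C@@H]1C[C@](C)(/C=C/C=C/c2ccccc2)[C@](C)(C(=O)OC)[C@@H](C(CC)=C)C1
F6 | step 15 | SO2 adduct of 23: methyl (1R,2S,5S,6R)-5-[(2R)-but-3-en-2-yl]-6-(but-1-en-2-yl)-2-(1,1-dioxido-5-phenyl-2,5-dihydrothiophen-2-yl)-1,2,4-trimethylcyclohex-3-ene-1-carboxylate (cis-2,5-disubstituted sulfolene, both diastereomers) | C=C[C@@H](C)[C@@H]1C(C)=C[C@](C)(C2C=CC(c3ccccc3)S2(=O)=O)[C@](C)(C(=O)OC)[C@H]1C(CC)=C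
F7 | step 15 | methyl (1R,3aR,4R,5S,7aS)-5-(1,1-dioxido-5-phenyl-2,5-dihydrothiophen-2-yl)-3-ethyl-1,4,5,7-tetramethyl-3a,4,5,7a-tetrahydro-1H-indene-4-carboxylate (cis-2,5-disubstituted sulfolene, both diastereomers) | CCC1=C[C@@H](C)[C@@H]2C(C)=C[C@](C)(C3C=CC(c4ccccc4)S3(=O)=O)[C@](C)(C(=O)OC)[C@@H]12
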